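I decided to count this flask in powers of ten of starting material cleared, because the question is whether it stops clearing before 2.5 min.

| flask | starting material | coupling partner | remark | time |
|---|---|---|---|---|
| autumn | 5 mM | 3 equiv (in portions, 3) | the very flask that is asked about, followed so far; portions every 2.5 s |  |
| winter | 10 mM | 3 equiv (in portions, 3) | run made earlier; portions every 2.5 s |  |
| flask | 5.0 mM | 3.00 equiv (in portions, 3) | the portions of coupling partner follow each other after 2.5 s, the first at the start | 2.5 min |

| autumn: time / s | autumn: first product / % | winter: time / min | winter: first product / % |
|---|---|---|---|
| 10.0 | 77.3 | 0.333 | 90.9 |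
| 12.0 | 81.4 | 0.667 | 91.4 |
| 15.0 | 84.8 | 1.00 | 90.9 |
| 20.0 | 87.7 | 1.33 | 91.0 |
| 25.0 | 89.4 | 2.00 | 90.1 |
| 30.0 | 90.4 | 2.50 | 90.5 |

(each reading ± 0.5 percentage points)

- equivalents of coupling partner to starting material, everything else as given, that leave most first product at 2.5 min
- the amount of first product then, in percent of the starting material charged
- the amount of first product with the amounts as given

- the analysis behind the earlier runs scatters by 0.5 percentage points, standard deviation

The autumn run is this flask followed so far, and the winter run supplied a plateau of first product, the mean of its readings:

plateau = 90.8%

I began with the main step, starting material with coupling partner. Its gap to the plateau in the autumn run fell from 14 percentage points at 10.0 s to 1.4 points at 25.0 s. That gave the decade time, the time in which this gap falls by one power of ten, as a pseudo-first-order reading with the coupling partner taken as constant: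

decade time = 15.2 s

decades by 2.5 min = 9.84

The later gap stands beside a scatter of 0.5 points per reading, so this is a rough reading. Counted by itself, the main step gives 9.84 decades, which I read as the whole charge turned to first product.

The second process is the shortfall from the whole charge down to the plateau, 90.8%; I set it in as a reading of the winter run and named no route for it. The third is a slow drift in the winter run: its earlier three readings average 0.53 points above its later three, beside a scatter of 0.5 points per reading. I did not subtract it, so I committed to 90.8% for the recipe and looked for the best charge below 3.00 equiv.

The forecast read the shortfall as “a fixed parallel loss, not as over-reaction” and gave 1.8 equiv (1.4 equiv to 2.4 equiv), 91% (90.3% to 91.9%) and 90.8% (90% to 91.4%).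

The flask gives 91.4% as charged, and 92.1% at 2.27 equiv.

    starting material + coupling partner → first product (k = 26.0 M⁻¹ s⁻¹)
    coupling partner + first product ⇌ bis adduct (K = 463 M⁻¹, k = 0.632 M⁻¹ s⁻¹)
    2 coupling partner → homo dimer (k = 7.57 M⁻¹ s⁻¹)

At 2.5 min the recipe flask holds 0.710% starting material, which is 2.15 decades against the 9.84 counted. Coupling partner stands at 2.05% of its charge, bis adduct at 7.93%, and homo dimer at 4.67 mM. The same flask read at 1.5 min has 5.92 decades on the count. It holds 1.32% starting material, which is 1.88 decades, and 91.5% first product.

The earlier runs and the new flask are simulated for an exercise, noise included.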